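**Strategy.** The dihydroisoquinoline is disconnected at C4–C4a with C4 returned to C8a: the precursor is an N-acetyl (S)-1-arylpropan-2-amine whose side chain sits on the future C8a of a 2,4-dioxygenated biaryl. Amide activation lets C8a attack the nitrilium carbon C1 at the ipso position, giving a spiro-fused five-membered 1-pyrroline; a 1,2-shift of C4 to the free C4a then enlarges it to the six-membered N-ring and rearomatizes the carbocycle. The step exploits the meta-dioxygenated carbocycle of the isoquinoline: C8a is para to O6 and ortho to O8, hence the nucleophilic site. C3 comes from L-alanine (sulfamidate), the C7–C1' bond from a Suzuki coupling.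

Key step: step 12

Assumption: the SMILES fixes only C3 as (S) and leaves the C7–C1' biaryl axis open, so the axis is not controlled; isoquinoline numbering is used for the target, and TIPS stands for tri(propan-2-yl)silyl.

**Step 1**
Reactants: 1 ethyl 2-methoxy-6-methylbenzoate; 2 ethyl (E)-but-2-enoate
Product: 4 ethyl 8-methoxy-3-methyl-1-oxo-1,2,3,4-tetrahydronaphthalene-2-carboxylate (racemic, keto/enol mixture), via lithiated toluate 3 (not isolated)
Conditions: LDA (2.2 equiv), THF, −78 °C; 2, −78 °C → rt; aq. HCl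
Reagents that add atoms: none
Why: Lateral lithiation of the ortho-toluate gives benzylic anion 3, which adds 1,4 to the crotonate, and the resulting ester enolate acylates itself on the neighbouring aryl ester (Michael–Dieckmann or Staunton–Weinreb annulation); the two new stereocenters are formed without control and are erased in step 4.

**Step 2**
Reactants: 4 ethyl 8-methoxy-3-methyl-1-oxo-1,2,3,4-tetrahydronaphthalene-2-carboxylate
Product: 5 8-methoxy-3-methyl-3,4-dihydronaphthalen-1(2H)-one (racemic)
Conditions: 6 M aq. HCl, AcOH, 100 °C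
Reagents that add atoms: none
Why: Acid hydrolysis of the β-keto ester and loss of CO2 from the β-keto acid (ester hydrolysis–decarboxylation) should leave the aryl methyl ether and the ketone untouched.

**Step 3**
Reactants: 5 8-methoxy-3-methyl-3,4-dihydronaphthalen-1(2H)-one
Product: 6 5-bromo-8-methoxy-3-methyl-3,4-dihydronaphthalen-1(2H)-one (racemic)
Conditions: NBS (1.05 equiv), MeCN, 0 °C → rt, dark
Reagents that add atoms: N-bromosuccinimide, BrN1C(=O)CCC1=O
Why: Electrophilic aromatic bromination should go to C5, which is para to the methoxy group and meta to the deactivating acyl carbon, with NBS in acetonitrile favouring ring over α-carbonyl bromination.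

**Step 4**
Reactants: 6 5-bromo-8-methoxy-3-methyl-3,4-dihydronaphthalen-1(2H)-one
Product: 8 5-bromo-8-methoxy-3-methylnaphthalen-1-ol, via 2-bromo ketone 7 (not isolated)
Conditions: PhNMe3Br3 (1.0 equiv), THF, 0 °C → rt; then LiBr, Li2CO3, DMF, 120 °C
Reagents that add atoms: none
Why: α-Bromination of the ketone at C2, its only enolizable position, and base-induced dehydrobromination give the naphthalen-1(4H)-one, which tautomerizes to the naphthol (dehydrohalogenation–aromatization); the aryl bromide is inert.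

**Step 5**
Reactants: 8 5-bromo-8-methoxy-3-methylnaphthalen-1-ol
Product: 9 [(5-bromo-8-methoxy-3-methylnaphthalen-1-yl)oxy]tri(propan-2-yl)silane
Conditions: TIPSOTf, 2,6-lutidine, CH2Cl2, 0 °C → rt
Reagents that add atoms: tri(propan-2-yl)silyl trifluoromethanesulfonate, CC(C)[Si](C(C)C)(C(C)C)OS(=O)(=O)C(F)(F)F
Why: O-Silylation with the silyl triflate, needed because the naphthol is crowded by the peri methoxy group, masks the OH for the organolithium, palladium and Tf2O steps.

**Step 6**
Reactants: 10 2-bromobenzene-1,3-diol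
Product: 11 2-bromo-4-iodobenzene-1,3-diol
Conditions: NIS (1.0 equiv), MeCN, −20 → 0 °C
Reagents that add atoms: N-iodosuccinimide, IN1C(=O)CCC1=O
Why: Electrophilic aromatic iodination of the symmetric diol can reach only C4 (equivalent to C6), ortho to one OH and para to the other, and one equivalent at low temperature should limit the 4,6-diiodide.

**Step 7**
Reactants: 11 2-bromo-4-iodobenzene-1,3-diol
Product: 12 2-bromo-6-iodo-3-(TIPS-oxy)phenol
Conditions: TIPSCl (1.05 equiv), imidazole, DMF, 0 °C
Reagents that add atoms: chlorotri(propan-2-yl)silane, CC(C)[Si](Cl)(C(C)C)C(C)C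
Why: Silyl ether formation is governed by sterics, so the bulky TIPS group should go to the OH flanked by Br and H rather than to the one flanked by Br and I.

**Step 8**
Reactants: 12 2-bromo-6-iodo-3-(TIPS-oxy)phenol
Product: 13 (2-bromo-4-iodo-3-methoxyphenoxy)tri(propan-2-yl)silane
Conditions: MeI, K2CO3, DMF, 0 °C → rt
Reagents that add atoms: iodomethane, CI
Why: Williamson O-methylation of the remaining acidic 2,6-dihalophenol proceeds under mild base, under which the aryl TIPS ether should survive.

**Step 9**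
Reactants: 13 (2-bromo-4-iodo-3-methoxyphenoxy)tri(propan-2-yl)silane; 14 tert-butyl (4S)-4-methyl-1,2,3-oxathiazolidine-3-carboxylate 2,2-dioxide
Product: 16 tert-butyl N-[(2S)-1-(3-bromo-2-methoxy-4-(TIPS-oxy)phenyl)propan-2-yl]carbamate, via aryl Grignard reagent 15 (not isolated)
Conditions: iPrMgCl·LiCl, THF, −20 °C; CuI (10 mol%), 14, −20 °C → rt; 1 M aq. HCl, rt
Reagents that add atoms: none
Why: Iodine–magnesium exchange is much faster at C–I than at the C–Br flanked by two oxygens, and the copper-catalysed SN2 opening of the cyclic sulfamidate occurs at its CH2–O carbon, so the (S) C–N stereocenter from L-alanine is carried over untouched; dilute acid then cleaves the N-sulfate and leaves Boc and TIPS in place.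

**Step 10**
Reactants: 9 [(5-bromo-8-methoxy-3-methylnaphthalen-1-yl)oxy]tri(propan-2-yl)silane; 16 tert-butyl N-[(2S)-1-(3-bromo-2-methoxy-4-(TIPS-oxy)phenyl)propan-2-yl]carbamate
Product: 18 tert-butyl N-[(2S)-1-(2-methoxy-3-[4-methoxy-7-methyl-5-(TIPS-oxy)naphthalen-1-yl]-4-(TIPS-oxy)phenyl)propan-2-yl]carbamate, via naphthyl borate 17 (not isolated)
Conditions: 9, n-BuLi, THF, −78 °C; B(OiPr)3, −78 °C → rt; then 16, Pd(OAc)2 (5 mol%), SPhos (10 mol%), aq. K3PO4, THF, 70 °C
Reagents that add atoms: none
Why: Bromine–lithium exchange and trapping with B(OiPr)3 give borate 17, which should undergo Suzuki–Miyaura coupling with the di-ortho-oxygenated bromide under a bulky electron-rich biarylphosphine; the carbamate N–H and both silyl ethers tolerate the aqueous phosphate base.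

**Step 11**
Reactants: 18 the biaryl Boc-carbamate
Product: 20 N-[(2S)-1-(2-methoxy-3-[4-methoxy-7-methyl-5-(TIPS-oxy)naphthalen-1-yl]-4-(TIPS-oxy)phenyl)propan-2-yl]acetamide, via ammonium chloride 19 (not isolated)
Conditions: HCl (4 M in dioxane), CH2Cl2, 0 °C → rt; evaporate; Ac2O, Et3N, CH2Cl2, 0 °C
Reagents that add atoms: acetic anhydride, CC(=O)OC(C)=O
Why: Anhydrous acid removes the Boc group by loss of isobutene and CO2 (carbamate acidolysis) without touching the aryl TIPS ethers, and the ammonium salt is N-acetylated in the same flask (amide formation); the stereocenter is not involved.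

**Step 12**
Reactants: 20 the biaryl acetamide
Product: 24 (3S)-7-(5-hydroxy-4-methoxy-7-methylnaphthalen-1-yl)-8-methoxy-1,3-dimethyl-3,4-dihydroisoquinolin-6-ol, via nitrilium triflate 21 (not isolated), via spiro cation 22 (not isolated), via bis-silyl dihydroisoquinoline 23 (not isolated)
Conditions: Tf2O (1.2 equiv), 2-chloropyridine (2 equiv), CH2Cl2, −78 → 0 °C; TfOH (2 equiv), 0 → 40 °C; aq. NaHCO3; then TBAF, THF, 0 °C → rt; aq. NH4Cl
Reagents that add atoms: none
Why: O-Triflation of the acetamide and loss of triflate give nitrilium ion 21, and the arene carbon that carries the side chain (future C8a), para to the silyloxy group (O6) and ortho to the methoxy group (O8), attacks the nitrilium carbon C1 in a 5-endo-dig ipso cyclization, because the only ortho position open to a normal six-ring closure is meta to both oxygens. The resulting spiro cation 22 holds the five-membered 1-pyrroline ring C8a–C1=N–C3–C4; under TfOH the basic imine nitrogen is protonated, which holds C1 in place, and C4 shifts from C8a to the neighbouring unsubstituted carbon (future C4a), so the five-membered ring is enlarged by one atom to the six-membered N-ring by a 1,2-alkyl shift, not by a new closure, and loss of the C4a proton rearomatizes the carbocycle. The closest known reaction types are the ipso ("abnormal") Bischler–Napieralski reaction of para-alkoxyphenethyl amides and the dienone–phenol rearrangement. No permanent stereocenter is formed: the spiro carbon is transient, and C3 is neither ionized nor enolizable here, so its (S) configuration should be retained. The step needs ipso over ortho attack, migration of C4 and not of C1, and migration to C4a and not to C8; the 2,4-dioxygenation pattern, N-protonation and the blocked, methoxy-bearing C8 (which has no proton to lose) should secure these. Fluoride then removes both silyl ethers from 23.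

**Compound list**
1 | ethyl 2-methoxy-6-methylbenzoate | CCOC(=O)c1c(C)cccc1OC | starting material
2 | ethyl (E)-but-2-enoate | C/C=C/C(=O)OCC | starting material
3 | [2-(ethoxycarbonyl)-3-methoxyphenyl]methyllithium | [Li]Cc1cccc(OC)c1C(=O)OCC | intermediate (not isolated)
4 | ethyl 8-methoxy-3-methyl-1-oxo-1,2,3,4-tetrahydronaphthalene-2-carboxylate (racemic) | CCOC(=O)C1C(C)Cc2cccc(OC)c2C1=O | intermediate
5 | 8-methoxy-3-methyl-3,4-dihydronaphthalen-1(2H)-one (racemic) | CC1CC(=O)c2c(OC)cccc2C1 | intermediate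
6 | 5-bromo-8-methoxy-3-methyl-3,4-dihydronaphthalen-1(2H)-one (racemic) | CC1CC(=O)c2c(OC)ccc(Br)c2C1 | intermediate
7 | 2,5-dibromo-8-methoxy-3-methyl-3,4-dihydronaphthalen-1(2H)-one | CC1Cc2c(Br)ccc(OC)c2C(=O)C1Br | intermediate (not isolated)
8 | 5-bromo-8-methoxy-3-methylnaphthalen-1-ol | Cc1cc(O)c2c(OC)ccc(Br)c2c1 | intermediate
9 | [(5-bromo-8-methoxy-3-methylnaphthalen-1-yl)oxy]tri(propan-2-yl)silane | Cc1cc(O[Si](C(C)C)(C(C)C)C(C)C)c2c(OC)ccc(Br)c2c1 | intermediate
10 | 2-bromobenzene-1,3-diol | Oc1cccc(O)c1Br | starting material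
11 | 2-bromo-4-iodobenzene-1,3-diol | Oc1ccc(I)c(O)c1Br | intermediate
12 | 2-bromo-6-iodo-3-(TIPS-oxy)phenol | Oc1c(I)ccc(O[Si](C(C)C)(C(C)C)C(C)C)c1Br | intermediate
13 | (2-bromo-4-iodo-3-methoxyphenoxy)tri(propan-2-yl)silane | COc1c(I)ccc(O[Si](C(C)C)(C(C)C)C(C)C)c1Br | intermediate
14 | tert-butyl (4S)-4-methyl-1,2,3-oxathiazolidine-3-carboxylate 2,2-dioxide | C[C@H]1COS(=O)(=O)N1C(=O)OC(C)(C)C | starting material
15 | [3-bromo-2-methoxy-4-(TIPS-oxy)phenyl]magnesium chloride (LiCl complex) | COc1c([Mg]Cl)ccc(O[Si](C(C)C)(C(C)C)C(C)C)c1Br | intermediate (not isolated)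
16 | tert-butyl N-[(2S)-1-(3-bromo-2-methoxy-4-(TIPS-oxy)phenyl)propan-2-yl]carbamate | C[C@H](NC(=O)OC(C)(C)C)Cc1ccc(O[Si](C(C)C)(C(C)C)C(C)C)c(Br)c1OC | intermediate
17 | lithium [4-methoxy-7-methyl-5-(TIPS-oxy)naphthalen-1-yl]tri(propan-2-yloxy)borate | [Li+].CC(C)O[B-](OC(C)C)(OC(C)C)c1ccc(OC)c2c(O[Si](C(C)C)(C(C)C)C(C)C)cc(C)cc12 | intermediate (not isolated)
18 | tert-butyl N-[(2S)-1-(2-methoxy-3-[4-methoxy-7-methyl-5-(TIPS-oxy)naphthalen-1-yl]-4-(TIPS-oxy)phenyl)propan-2-yl]carbamate | C[C@H](NC(=O)OC(C)(C)C)Cc1ccc(O[Si](C(C)C)(C(C)C)C(C)C)c(-c2ccc(OC)c3c(O[Si](C(C)C)(C(C)C)C(C)C)cc(C)cc23)c1OC | intermediate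
19 | (2S)-1-(2-methoxy-3-[4-methoxy-7-methyl-5-(TIPS-oxy)naphthalen-1-yl]-4-(TIPS-oxy)phenyl)propan-2-aminium chloride | C[C@H]([NH3+])Cc1ccc(O[Si](C(C)C)(C(C)C)C(C)C)c(-c2ccc(OC)c3c(O[Si](C(C)C)(C(C)C)C(C)C)cc(C)cc23)c1OC.[Cl-] | intermediate (not isolated)
20 | N-[(2S)-1-(2-methoxy-3-[4-methoxy-7-methyl-5-(TIPS-oxy)naphthalen-1-yl]-4-(TIPS-oxy)phenyl)propan-2-yl]acetamide | C[C@H](NC(C)=O)Cc1ccc(O[Si](C(C)C)(C(C)C)C(C)C)c(-c2ccc(OC)c3c(O[Si](C(C)C)(C(C)C)C(C)C)cc(C)cc23)c1OC | intermediate
21 | N-[(2S)-1-(2-methoxy-3-[4-methoxy-7-methyl-5-(TIPS-oxy)naphthalen-1-yl]-4-(TIPS-oxy)phenyl)propan-2-yl]ethanenitrilium triflate | C[C@H]([N+]#CC)Cc1ccc(O[Si](C(C)C)(C(C)C)C(C)C)c(-c2ccc(OC)c3c(O[Si](C(C)C)(C(C)C)C(C)C)cc(C)cc23)c1OC.[O-]S(=O)(=O)C(F)(F)F | intermediate (not isolated)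
22 | (3S)-6-methoxy-1,3-dimethyl-7-[4-methoxy-7-methyl-5-(TIPS-oxy)naphthalen-1-yl]-8-(TIPS-oxy)-2-azaspiro[4.5]deca-1,6,9-trien-8-ylium triflate (drawn as the O-silyl oxocarbenium form; spiro carbon unassigned) | CC1=N[C@@H](C)CC12C=CC(=[O+][Si](C(C)C)(C(C)C)C(C)C)C(-c3ccc(OC)c4c(O[Si](C(C)C)(C(C)C)C(C)C)cc(C)cc34)=C2OC.[O-]S(=O)(=O)C(F)(F)F | intermediate (not isolated)
23 | (3S)-8-methoxy-1,3-dimethyl-7-[4-methoxy-7-methyl-5-(TIPS-oxy)naphthalen-1-yl]-6-(TIPS-oxy)-3,4-dihydroisoquinoline | C[C@H]1Cc2cc(O[Si](C(C)C)(C(C)C)C(C)C)c(-c3ccc(OC)c4c(O[Si](C(C)C)(C(C)C)C(C)C)cc(C)cc34)c(OC)c2C(C)=N1 | intermediate (not isolated)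
24 | (3S)-7-(5-hydroxy-4-methoxy-7-methylnaphthalen-1-yl)-8-methoxy-1,3-dimethyl-3,4-dihydroisoquinolin-6-ol | C[C@H]1Cc2cc(O)c(-c3ccc(OC)c4c(O)cc(C)cc34)c(OC)c2C(C)=N1 | target

**Total step count:** 12
**Longest linear sequence:** 8 steps (steps 1–5, then 10, 11, 12)

**Steps most likely to fail**

1. Step 12. The spiro cation may rearrange by migration of C1 instead of C4, or the nitrilium ion may close slowly at the ortho carbon; either gives the regioisomeric ring. The 1,2-shift may also stall at the spiro stage. Early loss of silyl groups is harmless because fluoride follows.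
Fallback, from 20 back to 24: the one-pot cationic cascade is replaced by a two-stage sequence through an isolated neutral dienone. The same activation (Tf2O, 2-chloropyridine, CH2Cl2, −78 → −20 °C) is quenched cold with aq. NaHCO3, which should hydrolyse the silyl oxocarbenium ion to the spirodienone F1. F1 is isolated and rearranged in a separate dienone–phenol step (CF3CO2H with catalytic H2SO4, or BF3·OEt2, rt → 50 °C) to the 6-hydroxy dihydroisoquinoline F2, which still carries the naphthyl TIPS ether. TBAF in THF then gives 24.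

2. Step 10. Oxidative addition and transmetalation at the bromide flanked by OMe and OTIPS may be slow, so that protodeboronation of borate 17 wins.
Fallback, from 10 and borate 17 back to 18: the biaryl bond is made first, on the small unprotected ring. Suzuki coupling of 2-bromoresorcinol 10 with 17 (Pd(OAc)2, SPhos, K3PO4, dioxane/H2O) should give the 2-arylresorcinol F3. NIS iodinates the free resorcinol ring, far more reactive than the naphthyl ethers, at its only open activated position to give the iodo diol F4. TIPSCl/imidazole silylates the oxygen flanked by the aryl group and hydrogen to give the mono-silyl ether F5, and MeI/K2CO3 gives the methyl ether F6. Iodine–magnesium exchange and opening of 14 under the conditions of step 9 return to 18.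

3. Step 7. Silylation may occur at the more acidic, doubly flanked oxygen or at both oxygens (poor site selectivity).
Fallback, from 10 back to 12: the order of silylation and iodination is reversed. One equivalent of TIPSCl/imidazole on the symmetric diol 10 can give only one mono-ether, 2-bromo-3-(TIPS-oxy)phenol F7, which is separated from diol and bis-ether. Iodination of the remaining phenol (I2, tert-butylamine, toluene, 0 °C) should go ortho to OH and para to OSi, because the other activated position is shielded by the silyl group, and give 12.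

**Further compounds**
F1 | step 12 | (3S)-6-methoxy-1,3-dimethyl-7-[4-methoxy-7-methyl-5-(TIPS-oxy)naphthalen-1-yl]-2-azaspiro[4.5]deca-1,6,9-trien-8-one | CC1=N[C@@H](C)CC12C=CC(=O)C(-c3ccc(OC)c4c(O[Si](C(C)C)(C(C)C)C(C)C)cc(C)cc34)=C2OC
F2 | step 12 | (3S)-8-methoxy-1,3-dimethyl-7-[4-methoxy-7-methyl-5-(TIPS-oxy)naphthalen-1-yl]-3,4-dihydroisoquinolin-6-ol | C[C@H]1Cc2cc(O)c(-c3ccc(OC)c4c(O[Si](C(C)C)(C(C)C)C(C)C)cc(C)cc34)c(OC)c2C(C)=N1
F3 | step 10 | 2-[4-methoxy-7-methyl-5-(TIPS-oxy)naphthalen-1-yl]benzene-1,3-diol | Oc1cccc(O)c1-c1ccc(OC)c2c(O[Si](C(C)C)(C(C)C)C(C)C)cc(C)cc12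
F4 | step 10 | 4-iodo-2-[4-methoxy-7-methyl-5-(TIPS-oxy)naphthalen-1-yl]benzene-1,3-diol | Oc1ccc(I)c(O)c1-c1ccc(OC)c2c(O[Si](C(C)C)(C(C)C)C(C)C)cc(C)cc12
F5 | step 10 | 6-iodo-2-[4-methoxy-7-methyl-5-(TIPS-oxy)naphthalen-1-yl]-3-(TIPS-oxy)phenol | Oc1c(I)ccc(O[Si](C(C)C)(C(C)C)C(C)C)c1-c1ccc(OC)c2c(O[Si](C(C)C)(C(C)C)C(C)C)cc(C)cc12
F6 | step 10 | {4-iodo-3-methoxy-2-[4-methoxy-7-methyl-5-(TIPS-oxy)naphthalen-1-yl]phenoxy}tri(propan-2-yl)silane | COc1c(I)ccc(O[Si](C(C)C)(C(C)C)C(C)C)c1-c1ccc(OC)c2c(O[Si](C(C)C)(C(C)C)C(C)C)cc(C)cc12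
F7 | step 7 | 2-bromo-3-(TIPS-oxy)phenol | Oc1cccc(O[Si](C(C)C)(C(C)C)C(C)C)c1Br
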